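**Retrosynthetic overview**
- Abyssinone-IV is (2S)-7-hydroxy-2-[4-hydroxy-3,5-diprenylphenyl]chroman-4-one; the SMILES centre [C@@H] is S, the natural flavanone configuration.
- Key disconnection: the C2–aryl bond, made by a catalytic enantioselective conjugate addition of an arylboronic acid to a chromone; this step sets the only stereocentre.
- The benzopyranone (A/C) ring system is bought intact as 7-hydroxychromone, so no ring-forming step is needed; the B ring is attached last.
- The B-ring boronic acid comes from 4-bromophenol by double ortho C-prenylation, MOM protection and Br→B exchange.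
- Both phenols are carried as MOM ethers and unmasked together under acid, because base racemises 4'-hydroxyflavanones by ring opening.

Assumption: the facial selectivity of the Pd/t-BuPyOx conjugate addition on chromones follows the cyclic-enone model, in which the (S)-ligand gives (R)-flavanones, so the (R)-ligand is used. This is assigned by analogy and should be confirmed on the product by CD (2S: positive Cotton effect near 330 nm, negative near 290 nm).

**Route**

Step 1
Reactants: 1, 4-bromophenol; 2, prenyl bromide (1-bromo-3-methylbut-2-ene, 2.2 equiv)
Product: 3, 4-bromo-2,6-bis(3-methylbut-2-en-1-yl)phenol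
Conditions: NaH (2.2 equiv), toluene, 0 °C → rt; chromatography (mono-prenyl phenol recycled)
Reagents that add atoms: prenyl bromide, CC(C)=CCBr (two equivalents incorporated)
Why: Ortho C-alkylation of a tight sodium phenoxide ion pair in a non-polar solvent; the para position is blocked by Br, so both prenyl groups go ortho. A modest yield (about 25–40%) is expected.

Step 2
Reactants: 3; 4, chloromethyl methyl ether (MOMCl)
Product: 5, 5-bromo-2-(methoxymethoxy)-1,3-bis(3-methylbut-2-en-1-yl)benzene
Conditions: NaH, MOMCl, DMF, 0 °C → rt
Reagents that add atoms: MOMCl, COCCl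
Why: Williamson-type O-alkylation; the small, reactive MOMCl caps the hindered 2,6-dialkylphenoxide.

Step 3
Reactants: 5; 6, triisopropyl borate
Product: 7, [4-(methoxymethoxy)-3,5-bis(3-methylbut-2-en-1-yl)phenyl]boronic acid
Conditions: n-BuLi (1.1 equiv), THF, −78 °C; B(OiPr)3, −78 °C → rt; sat. aq NH4Cl
Reagents that add atoms: triisopropyl borate, CC(C)OB(OC(C)C)OC(C)C; water, O (hydrolysis to B(OH)2)
Why: Bromine–lithium exchange at −78 °C outpaces benzylic/allylic deprotonation, and borate trapping with hydrolysis gives the boronic acid. MOM and prenyl groups are inert.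

Step 4
Reactants: 8, 7-hydroxychromone (7-hydroxy-4H-chromen-4-one); 4, MOMCl
Product: 9, 7-(methoxymethoxy)-4H-chromen-4-one
Conditions: MOMCl, iPr2NEt, CH2Cl2, 0 °C → rt
Reagents that add atoms: MOMCl, COCCl
Why: Phenol O-alkylation with a non-nucleophilic amine base, which avoids the pyrone ring opening that hydroxide or secondary amines cause.

Step 5
Reactants: 9 (1.0 equiv); 7 (2.0 equiv)
Product: 10, (2S)-7-(methoxymethoxy)-2-[4-(methoxymethoxy)-3,5-bis(3-methylbut-2-en-1-yl)phenyl]chroman-4-one
Conditions: Pd(OCOCF3)2 (5 mol%), (R)-t-BuPyOx [(R)-4-tert-butyl-2-(pyridin-2-yl)-4,5-dihydrooxazole, CC(C)(C)[C@@H]1COC(=N1)c1ccccn1] (6 mol%), NH4PF6 (30 mol%), H2O (5 equiv), ClCH2CH2Cl, 60 °C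
Reagents that add atoms: none beyond reactants 7 and 9 (the C3–H comes from water)
Why: Pd(II)/pyridine-oxazoline-catalysed asymmetric conjugate addition: transmetalation, enantio-determining aryl insertion at C2, and protonation of the Pd enolate. The (R)-ligand shields one enone face to give the 2S centre, and the base-free conditions prevent retro-oxa-Michael racemisation; the trisubstituted prenyl alkenes are poor ligands for Pd.

Step 6
Reactants: 10
Product: 11, abyssinone-IV, (2S)-7-hydroxy-2-[4-hydroxy-3,5-bis(3-methylbut-2-en-1-yl)phenyl]chroman-4-one
Conditions: 3 M aq HCl, MeOH, 45–50 °C, about 1 h (monitor and stop at full conversion)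
Reagents that add atoms: none
Why: Acid-catalysed acetal (MOM) hydrolysis frees both phenols. Flavanones are configurationally stable in mild acid, so the 2S centre is retained, and the short, mild exposure limits cyclisation of prenyl onto the new phenol.

**Compound list**
1 | 4-bromophenol | Oc1ccc(Br)cc1 | starting material
2 | prenyl bromide | CC(C)=CCBr | starting material
3 | 4-bromo-2,6-bis(3-methylbut-2-en-1-yl)phenol | CC(C)=CCc1cc(Br)cc(CC=C(C)C)c1O | intermediate
4 | chloromethyl methyl ether (MOMCl) | COCCl | starting material
5 | 5-bromo-2-(methoxymethoxy)-1,3-bis(3-methylbut-2-en-1-yl)benzene | CC(C)=CCc1cc(Br)cc(CC=C(C)C)c1OCOC | intermediate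
6 | triisopropyl borate | CC(C)OB(OC(C)C)OC(C)C | starting material
7 | [4-(methoxymethoxy)-3,5-bis(3-methylbut-2-en-1-yl)phenyl]boronic acid | CC(C)=CCc1cc(B(O)O)cc(CC=C(C)C)c1OCOC | intermediate
8 | 7-hydroxychromone | O=c1ccoc2cc(O)ccc12 | starting material
9 | 7-(methoxymethoxy)-4H-chromen-4-one | COCOc1ccc2c(c1)occc2=O | intermediate
10 | (2S)-7-(methoxymethoxy)-2-[4-(methoxymethoxy)-3,5-bis(3-methylbut-2-en-1-yl)phenyl]chroman-4-one | CC(C)=CCc1cc([C@@H]2CC(=O)c3ccc(OCOC)cc3O2)cc(CC=C(C)C)c1OCOC | intermediate
11 | abyssinone-IV, (2S)-7-hydroxy-2-[4-hydroxy-3,5-bis(3-methylbut-2-en-1-yl)phenyl]chroman-4-one | CC(C)=CCc1cc([C@@H]2CC(=O)c3ccc(O)cc3O2)cc(CC=C(C)C)c1O | target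

**Totals**
Total steps: 6. Longest linear sequence: 5 (steps 1 → 2 → 3 → 5 → 6); step 4 is a one-step convergent branch.

**Three steps most likely to fail, with fallbacks**
1. Step 5 (asymmetric conjugate addition). Risks: the electron-rich 7-alkoxychromone is a sluggish acceptor, the electron-rich boronic acid can protodeboronate, and ee or sense of induction may fall short. Fallback: change the bond construction to an enantioselective oxa-Michael ring closure.
   - Convert bromide 5 to the aldehyde (n-BuLi, DMF).
   - Knoevenagel-condense it with tert-butyl 3-[2-hydroxy-4-(methoxymethoxy)phenyl]-3-oxopropanoate.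
   - Cyclise the alkylidene β-ketoester with a cinchona-derived bifunctional thiourea, then de-tert-butylate and decarboxylate to 10.
2. Step 1 (double ortho C-prenylation). Risks: O-alkylation, mono-alkylation and chroman by-products giving low yield. Fallback: start from 2,4,6-tribromophenol MOM ether and install each prenyl by ortho-selective Br/Li exchange, transmetalation to copper and allylation with prenyl bromide, done twice. The para bromine is kept for the borylation.
3. Step 6 (global MOM removal). Risk: acid-promoted cyclisation of an ortho prenyl onto the liberated 4'-OH to give a 2,2-dimethylchroman, or alkene hydration. Fallback: change the protecting-group strategy to TBS ethers on both phenols (installed in steps 2 and 4) and cleave at the end with HF·pyridine or KHF2/MeOH. This avoids both strong acid and the basic conditions that would racemise C2.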